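## Retrosynthetic overview
1. The C5–H stereocentre of the butenolide is set in the last step. A catalytic asymmetric proton transfer moves the C=C of a β,γ-unsaturated lactone into conjugation, so no C–C or C–O bond is formed at that carbon.
2. The lactone ring is bought rather than closed. An α-homoprenyl furanone is aromatised to a 2-siloxyfuran linchpin, lithiated at C5 and allylated, which makes the Cγ–CH2 bond.
3. The allylic bromide partner comes from E-selective SeO2 oxidation of the prenyl terminus of a nerol-derived chromene.
4. In the chromene, the C2–O bond is made first. A Pd-AAA of a hindered 2-vinylphenol with neryl carbonate sets the tertiary ether, and RCM then closes C3=C4. This avoids the racemic quinone-methide/oxa-6π route.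
5. Ring order: arene (bought), then pyran (RCM), then lactone (bought ring, de-aromatised at the end).

Assumption 1: the sense of induction in step 5 is assigned by analogy, and the catalyst in step 13 is chosen so that (5R) is formed. Both ligand antipodes and both pseudo-enantiomeric cinchona catalysts are available, so configuration is checked at 8 and 17 and the catalyst hand is switched if needed, with no other change.
Assumption 2: 3-bromofuran-2(5H)-one and 5-bromo-2-methylpent-2-ene are taken as catalogue compounds.
Handling: from step 6 onward, keep material at or below 40 °C and away from light, because 2H-chromenes racemise by reversible electrocyclic ring opening.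

## Route

**Step 1**
Reactants: 1, 2-methylhydroquinone
Product: 2, 2-methyl-4-(triisopropylsilyloxy)phenol
Conditions: TIPSCl (1.0 equiv), imidazole, DMF, 0 °C
Reagents that add atoms: TIPSCl, CC(C)[Si](Cl)(C(C)C)C(C)C
Why: Sterically controlled mono-O-silylation, in which the bulky chloride takes the unflanked OH and leaves the OH next to the methyl group, the future ring oxygen, free.

**Step 2**
Reactants: 2
Product: 3, 2-hydroxy-3-methyl-5-(triisopropylsilyloxy)benzaldehyde
Conditions: MgCl2, Et3N, (CH2O)n, MeCN, reflux
Reagents that add atoms: paraformaldehyde, C=O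
Why: Magnesium-phenoxide-directed ortho-formylation (Casnati–Skattebøl) can only reach the single free ortho carbon, and the aryl OTIPS group tolerates the conditions.

**Step 3**
Reactants: 3
Product: 4, 2-ethenyl-6-methyl-4-(triisopropylsilyloxy)phenol
Conditions: Ph3PCH3Br (2.5 equiv), KOtBu (2.4 equiv), THF, 0 °C to rt; use promptly (BHT)
Reagents that add atoms: methyltriphenylphosphonium bromide, C[P+](c1ccccc1)(c1ccccc1)c1ccccc1.[Br-]
Why: Wittig methylenation of a salicylaldehyde, with the extra equivalent of ylide consumed by the phenol.

**Step 4**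
Reactants: 5, nerol ((2Z)-3,7-dimethylocta-2,6-dien-1-ol, ≥97% Z)
Product: 6, neryl methyl carbonate
Conditions: ClCO2Me, pyridine, CH2Cl2, 0 °C
Reagents that add atoms: methyl chloroformate, COC(=O)Cl
Why: Simple O-acylation that gives an ionisable group releasing its own base (MeO−/CO2) in the next step.

**Step 5 (key step A)**
Reactants: 4 and 6
Product: 7, (S)-{4-[(3,7-dimethylocta-1,6-dien-3-yl)oxy]-3-ethenyl-5-methylphenoxy}triisopropylsilane (the (S)-linalyl aryl ether)
Conditions: Pd2(dba)3·CHCl3 (2 mol %), (R,R)-DACH-phenyl Trost ligand (6 mol %), CH2Cl2, 0 °C to rt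
Reagents that add atoms: none
Why: Trost asymmetric allylic O-alkylation, in which the 1,1-disubstituted π-allyl-Pd exchanges faces through its CH2 terminus (π-σ-π), the ligand pocket directs phenol attack anti to Pd at the tertiary terminus of one face to set C2 as (S), the Z-carbonate is used because that geometry gives the higher ee in this ligand family, and the electron-rich aryloxide is too poor a leaving group for the product to re-ionise.

**Step 6**
Reactants: 7
Product: 8, (S)-{[2,8-dimethyl-2-(4-methylpent-3-en-1-yl)-2H-chromen-6-yl]oxy}triisopropylsilane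
Conditions: Grubbs II (3 mol %), CH2Cl2 (5 mM), 35 °C, dark
Reagents that add atoms: none
Why: Ring-closing metathesis in which Ru loads on the styrene and closes onto the only other monosubstituted alkene (six-membered ring, gem-disubstituent assistance), the competing linalool-type cyclopentene closure onto the trisubstituted alkene is slow without a free allylic OH, and the C2–O bond is untouched so (S) is retained.

**Step 7**
Reactants: 8
Product: 9, (E)-5-[(S)-2,8-dimethyl-6-(triisopropylsilyloxy)-2H-chromen-2-yl]-2-methylpent-2-en-1-ol
Conditions: SeO2 (0.3 equiv), tBuOOH, salicylic acid (cat.), CH2Cl2, 0 °C to rt; then NaBH4, MeOH, 0 °C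
Reagents that add atoms: SeO2, O=[Se]=O; tert-butyl hydroperoxide, CC(C)(C)OO (source of O)
Why: Catalytic SeO2 allylic oxidation (ene/[2,3] sequence) selects the E-methyl of the gem-dimethyl alkene, the chromene alkene has no allylic C–H (C2 is quaternary), and the borohydride returns over-oxidised enal to the alcohol.

**Step 8**
Reactants: 9
Product: 10, (S)-{[2-((E)-5-bromo-4-methylpent-3-en-1-yl)-2,8-dimethyl-2H-chromen-6-yl]oxy}triisopropylsilane
Conditions: CBr4, PPh3, 2,6-lutidine, CH2Cl2, −20 °C; use at once
Reagents that add atoms: CBr4, BrC(Br)(Br)Br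
Why: The Appel reaction converts the primary allylic alcohol under neutral conditions without allylic transposition or E/Z loss.

**Step 9**
Reactants: 11, 3-bromofuran-2(5H)-one; 12, 5-bromo-2-methylpent-2-ene
Product: 13, 3-(4-methylpent-3-en-1-yl)furan-2(5H)-one
Conditions: 12, Zn dust, LiCl, cat. I2, THF, 50 °C; then 11, PdCl2(dppf) (3 mol %), THF, rt
Reagents that add atoms: none
Why: Negishi sp2–sp3 coupling of an α-haloenoate, where the base-free alkylzinc spares the acidic γ-CH2 and dppf suppresses β-hydride elimination.

**Step 10**
Reactants: 13
Product: 14, triisopropyl{[3-(4-methylpent-3-en-1-yl)furan-2-yl]oxy}silane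
Conditions: TIPSOTf, Et3N, CH2Cl2, 0 °C
Reagents that add atoms: TIPSOTf, CC(C)[Si](C(C)C)(C(C)C)OS(=O)(=O)C(F)(F)F
Why: Soft enolisation with O-silylation of the butenolide, driven by aromatisation to the 2-siloxyfuran.

**Step 11 (fragment union)**
Reactants: 14 (1.3 equiv) and 10
Product: 15, 5-allylated 2-siloxyfuran (2-OTIPS, 3-homoprenyl, 5-[(E)-2-methyl-5-((S)-chromenyl)pent-2-enyl]; aryl OTIPS retained)
Conditions: 14, s-BuLi, TMEDA, THF, −78 to −20 °C; then 10, −78 °C to rt
Reagents that add atoms: none
Why: α-Lithiation of the furan at its only free α-position (C5) is followed by SN2 alkylation at the primary allylic bromide, SN2′ being blocked by the substituted alkene terminus, and TIPS is robust enough to survive s-BuLi.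

**Step 12**
Reactants: 15
Product: 16, 5-{(E)-5-[(S)-6-hydroxy-2,8-dimethyl-2H-chromen-2-yl]-2-methylpent-2-en-1-yl}-3-(4-methylpent-3-en-1-yl)furan-2(3H)-one (β,γ-unsaturated lactone, about 1:1 at C3, which is inconsequential)
Conditions: TBAF (2.5 equiv) premixed with AcOH (5 equiv), THF, −78 to −20 °C; cold pH 7 quench; fast chromatography under Ar
Reagents that add atoms: none
Why: Fluoride removes both TIPS groups and the liberated furanolate, like dienolate anions generally, is protonated kinetically at Cα to give the deconjugated 2(3H)-furanone; any conjugated racemic isomer is separated and recycled through step 10 conditions.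

**Step 13 (key step B)**
Reactants: 16
Product: 17, tuberatolide B, (5R)-5-{(2E)-5-[(2S)-6-hydroxy-2,8-dimethyl-2H-chromen-2-yl]-2-methylpent-2-en-1-yl}-3-(4-methylpent-3-en-1-yl)furan-2(5H)-one
Conditions: quinine- or quinidine-derived 6′-OH, 9-O-aryl cinchona catalyst (cupreine or cupreidine aryl ether, 10 mol %, pseudo-enantiomer giving the (5R)-butenolide), CH2Cl2, −20 °C, Ar, dark; final chiral-phase HPLC polish
Reagents that add atoms: none
Why: This is an organocatalytic asymmetric olefin isomerisation by proton-transfer catalysis, in which the quinuclidine removes the α-H (both C3 epimers converge on one achiral furanolate held by the 6′-OH) and the resulting ammonium delivers H+ to one face of Cγ to set (5R), while the substrate phenol is about 8 pK units less acidic than that ammonium, so it should not be a competitive achiral proton source.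

With two independent catalyst-controlled centres, the main stereochemical impurity is the diastereomer. That diastereomer is removed by HPLC, and the ee of 17 itself is amplified.

## Compound list

| No. | Name | SMILES | Role |
|---|---|---|---|
| 1 | 2-methylhydroquinone | Cc1cc(O)ccc1O | starting material |
| 2 | 2-methyl-4-(TIPSO)phenol | Cc1cc(O[Si](C(C)C)(C(C)C)C(C)C)ccc1O | intermediate |
| 3 | 2-hydroxy-3-methyl-5-(TIPSO)benzaldehyde | Cc1cc(O[Si](C(C)C)(C(C)C)C(C)C)cc(C=O)c1O | intermediate |
| 4 | 2-ethenyl-6-methyl-4-(TIPSO)phenol | Cc1cc(O[Si](C(C)C)(C(C)C)C(C)C)cc(C=C)c1O | intermediate |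
| 5 | nerol | CC(C)=CCC/C(C)=C\CO | starting material |
| 6 | neryl methyl carbonate | CC(C)=CCC/C(C)=C\COC(=O)OC | intermediate |
| 7 | (S)-linalyl aryl ether | C=C[C@](C)(CCC=C(C)C)Oc1c(C)cc(O[Si](C(C)C)(C(C)C)C(C)C)cc1C=C | intermediate |
| 8 | (S)-6-TIPSO-2,8-dimethyl-2-homoprenyl-2H-chromene | CC(C)=CCC[C@@]1(C)C=Cc2cc(O[Si](C(C)C)(C(C)C)C(C)C)cc(C)c2O1 | intermediate |
| 9 | (S,E)-allylic alcohol | OC/C(C)=C/CC[C@@]1(C)C=Cc2cc(O[Si](C(C)C)(C(C)C)C(C)C)cc(C)c2O1 | intermediate |
| 10 | (S,E)-allylic bromide | BrC/C(C)=C/CC[C@@]1(C)C=Cc2cc(O[Si](C(C)C)(C(C)C)C(C)C)cc(C)c2O1 | intermediate |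
| 11 | 3-bromofuran-2(5H)-one | O=C1OCC=C1Br | starting material |
| 12 | 5-bromo-2-methylpent-2-ene | CC(C)=CCCBr | starting material |
| 13 | 3-(4-methylpent-3-enyl)furan-2(5H)-one | CC(C)=CCCC1=CCOC1=O | intermediate |
| 14 | 3-(4-methylpent-3-enyl)-2-(TIPSO)furan | CC(C)=CCCc1ccoc1O[Si](C(C)C)(C(C)C)C(C)C | intermediate |
| 15 | coupled bis-TIPS siloxyfuran | CC(C)=CCCc1cc(C/C(C)=C/CC[C@@]2(C)C=Cc3cc(O[Si](C(C)C)(C(C)C)C(C)C)cc(C)c3O2)oc1O[Si](C(C)C)(C(C)C)C(C)C | intermediate |
| 16 | β,γ-unsaturated lactone phenol (C3 epimers) | CC(C)=CCCC1C=C(C/C(C)=C/CC[C@@]2(C)C=Cc3cc(O)cc(C)c3O2)OC1=O | intermediate |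
| 17 | tuberatolide B | CC(C)=CCCC1=C[C@@H](C/C(C)=C/CC[C@@]2(C)C=Cc3cc(O)cc(C)c3O2)OC1=O | target |

## Summary

Total steps: 13.
Longest linear sequence: 10 steps (1, 2, 3, 5, 6, 7, 8, 11, 12, 13, starting from 2-methylhydroquinone).

**Three steps most likely to fail**

1. **Step 5.** A 2,6-disubstituted phenol must form a tertiary ether, so branched/linear ratio, ee and rate are all uncertain.
   Fallback: never break the C2–O bond.
   - Sharpless epoxidation of geraniol with L-(+)-DET gives the (2S,3S)-epoxide.
   - The derived epoxy chloride is treated with n-BuLi to give (S)-dehydrolinalool.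
   - Sonogashira coupling with an ortho-bromo aryl iodide and Lindlar semi-reduction give the Z-alkene.
   - Intramolecular Pd-catalysed aryl C–O coupling of the tertiary alcohol closes the chromene.
2. **Step 13.** The substrate is α,γ-disubstituted and carries a free phenol, so ee or turnover may be poor.
   Fallback: set the carbinol by C=O chemistry.
   - Bromide 10 is taken to the nitrile and then the β,γ-unsaturated aldehyde.
   - Addition of the alkynyl anion of 6-methylhept-5-en-1-yne and oxidation give the ynone.
   - Noyori transfer hydrogenation sets the propargylic alcohol.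
   - Red-Al/I2 trans-hydroalumination–iodination followed by Pd-catalysed carbonylative lactonisation gives the butenolide, with the silyl group removed last.
3. **Step 12.** The α- versus γ-protonation ratio is uncertain, and racemic conjugated lactone could leak through.
   Fallback: drop the siloxyfuran.
   - Perillene is made by Kumada coupling of 3-bromofuran with homoprenyl-MgBr.
   - It is metalated at C5 with LiTMP and alkylated with 10.
   - The remaining α-position is lithiated, borylated and oxidised with H2O2.
   - The resulting 2-hydroxyfuran tautomerises kinetically to the 2(3H)-one, and the aryl OTIPS group stays on through the isomerisation and is cleaved afterwards with HF·pyridine.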